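**Retrosynthetic overview**

1. 23 ⇐ 22 (C14 acetylation) ⇐ 21 ⇐ 19 + umbelliferone 20 (C11–O bond) ⇐ 18 (alkenyl oxirane; formate hydrogenolysis sets C9–H) ⇐ 17 ⇐ 14 (C9 ketone: C12 by α-methylenation, C11 by sulfonium ylide).
2. 14 ⇐ 11 (hydride sets C3–OH; O3/O14 acetonide) ⇐ 9 (reductive methylation sets C5–H and C4) ⇐ 7.
3. Key disconnection, ring A by [3+3]: C1–C2 and C4–C5 are formed between the achiral dione acetal 3 (C1 acetal and C5 carbonyl on quaternary C10) and the bis-silyl dienol ether 4 of methyl acetoacetate (C2–C3–C4 plus C14); the ring closure desymmetrises 3 and sets C10.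
4. Enabling feature: in ring A the C3 oxygen lies between C2 and C4, and C4 carries the oxidised carbon C14, so C2–C3–C4(–C14) is an acetoacetate unit nucleophilic at C2 and C4. The quaternary C10 lies between C1 and C5, so it can carry an aldehyde-level C1 and a ketone-level C5 with nothing enolisable between them; the twin carbonyl C9 of ring B makes that precursor symmetric.
5. Ring order: ring B is bought (1); ring A closes in step 2; the dioxolane (C9), oxirane (C9/C11) and acetonide (O3/O14) are temporary rings.

Key step: step 2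

Remark on numbering: drimane numbering is used (ring A = C1–C5 and C10; ring B = C5–C10; C11 is the oxymethylene on C9, C12 the methylidene carbon on C8, C13 the methyl and C14 the oxymethyl on C4, C15 the methyl on C10); the target read from its SMILES is (3R,4R,5S,9R,10R).

Remark on step 2: the sense of induction of the chiral acid cannot be predicted with certainty; the catalyst antipode that delivers (4aR)-7 is the one meant.

Step 1
Reactants: 1 2-methylcyclohexane-1,3-dione
Product: 3 2-(dimethoxymethyl)-2-methylcyclohexane-1,3-dione, via silyl enol ether 2 (not isolated)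
Conditions: TMSCl, Et3N, MeCN, rt; then HC(OMe)3, TMSOTf (5 mol%), CH2Cl2, −78 to −30 °C
Reagents that add atoms: chlorotrimethylsilane, C[Si](C)(C)Cl (silyl group of 2 only); trimethyl orthoformate, COC(OC)OC
Why: Mukaiyama-type alkylation, in which the vinylogous silyl ester 2 attacks the dimethoxycarbenium ion at C10 and creates the quaternary carbon without a stereocentre, since 3 keeps a mirror plane.

Step 2
Reactants: 3 2-(dimethoxymethyl)-2-methylcyclohexane-1,3-dione; 4 1-methoxy-1,3-bis(trimethylsilyloxy)buta-1,3-diene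
Product: 7 methyl (4aR)-4a-methyl-2,5-dioxo-2,4a,5,6,7,8-hexahydronaphthalene-1-carboxylate, via silyl ketene acetal 5 (not isolated), via silyl aldolate 6 (not isolated)
Conditions: 4 (1.2 equiv), chiral imidodiphosphorimidate acid [(ArO)2P(=NSO2CF3)]2NH with (ArO)2 = 3,3'-diaryl-1,1'-bi-2-naphtholate (3 mol%), toluene, −78 to −40 °C; then DBU (2.5 equiv), −40 °C to rt
Reagents that add atoms: none
Why: Proposed new method: the confined chiral acid is silylated by 4 to a silylium–counteranion pair that ionises the acetal of 3 (loss of methoxytrimethylsilane), so the terminal diene carbon C2 adds to the C1 oxocarbenium ion (vinylogous Mukaiyama addition, C1–C2) and leaves a silyl ketene acetal that is nucleophilic at C4. That carbon then closes ring A by a 6-(enolexo)-exo-trig Mukaiyama aldol addition onto one of the two enantiotopic ring carbonyls (C4–C5), and DBU expels trimethylsilanol and methanol (E1cB) to give the cross-conjugated dienone 7. The closest known reaction type is the TiCl4-mediated [3+3] cyclocondensation of 1,3-bis(silyloxy)-1,3-dienes with β-keto acetals, which forms the same two bonds in the same order, taken together with silylium-counteranion-directed Mukaiyama aldol additions to ketones and acid-catalysed Hajos–Parrish-type desymmetrising aldolisations of 2,2-disubstituted cyclohexane-1,3-diones. The only lasting stereocentre, C10, is fixed by which carbonyl (C5 or C9) is attacked inside the chiral anion pocket (catalyst control), while the transient centres at C1, C4 and C5 are erased by the eliminations, so C1 epimers converge. The step needs chemoselectivity (acetal before ketone, C2 before C4), secured by the higher electrophilicity of the oxocarbenium ion and the higher nucleophilicity of the diene terminus, and a six-membered transition state exists only for C4 onto C5 or C9.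

Step 3
Reactants: 7 methyl (4aR)-4a-methyl-2,5-dioxo-2,4a,5,6,7,8-hexahydronaphthalene-1-carboxylate
Product: 8 methyl (4aR)-5,5-(ethylenedioxy)-4a-methyl-2-oxo-2,4a,5,6,7,8-hexahydronaphthalene-1-carboxylate
Conditions: (TMSOCH2)2, TMSOTf (2 mol%), CH2Cl2, −78 to −20 °C
Reagents that add atoms: 1,2-bis(trimethylsilyloxy)ethane, C[Si](C)(C)OCCO[Si](C)(C)C
Why: silyl-triflate-catalysed ketalisation should take the saturated C9 ketone and leave the cross-conjugated, ester-flanked C3 carbonyl, as in the classical selective ketalisation of the saturated carbonyl of bicyclic enediones; no stereocentre is formed.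

Step 4
Reactants: 8 methyl (4aR)-5,5-(ethylenedioxy)-4a-methyl-2-oxo-2,4a,5,6,7,8-hexahydronaphthalene-1-carboxylate
Product: 9 methyl (4aR)-5,5-(ethylenedioxy)-4a-methyl-2-oxo-2,3,4,4a,5,6,7,8-octahydronaphthalene-1-carboxylate
Conditions: H2 (1 atm), RhCl(PPh3)3 (5 mol%), benzene–EtOH, rt
Reagents that add atoms: none
Why: homogeneous hydrogenation with RhCl(PPh3)3 should saturate the disubstituted C1=C2 bond of the cross-conjugated dienone and leave the tetrasubstituted, ester-bearing C4=C5 bond, as known for steroidal 1,4-dien-3-ones; no stereocentre is formed.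

Step 5
Reactants: 9 methyl (4aR)-5,5-(ethylenedioxy)-4a-methyl-2-oxo-2,3,4,4a,5,6,7,8-octahydronaphthalene-1-carboxylate
Product: 11 methyl (1S,4aR,8aS)-5,5-(ethylenedioxy)-1,4a-dimethyl-2-oxodecahydronaphthalene-1-carboxylate, via lithium enolate 10 (not isolated)
Conditions: Li (2.2 equiv), t-BuOH (1.0 equiv), NH3(l)–THF, −78 °C; isoprene; then MeI, −78 °C to rt
Reagents that add atoms: lithium, [Li] (counter-ion of 10 only); iodomethane, CI
Why: Birch-type reductive alkylation of an alkylidene β-keto ester, in which protonation of C5 gives the trans ring fusion (H anti to the axial C15 methyl) and enolate 10 is methylated at C4 on the face anti to C15, so the ester carbon C14 ends axial and C13 equatorial.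

Step 6
Reactants: 11 methyl (1S,4aR,8aS)-5,5-(ethylenedioxy)-1,4a-dimethyl-2-oxodecahydronaphthalene-1-carboxylate
Product: 12 (1R,2R,4aR,8aR)-5,5-(ethylenedioxy)-1-(hydroxymethyl)-1,4a-dimethyldecahydronaphthalen-2-ol
Conditions: LiAlH4, THF, 0 °C to rt
Reagents that add atoms: none
Why: hydride reduction, in which axial attack on the C3 ketone from the face anti to the axial C14 group gives the equatorial C3 alcohol and the neopentyl ester is reduced to the primary C14 alcohol.

Step 7
Reactants: 12 (1R,2R,4aR,8aR)-5,5-(ethylenedioxy)-1-(hydroxymethyl)-1,4a-dimethyldecahydronaphthalen-2-ol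
Product: 13 3,14-dihydroxy-11,12-dinordriman-9-one (C3, C4, C5, C10 as in 23)
Conditions: 1 M HCl, THF, rt
Reagents that add atoms: water, O
Why: acid-catalysed acetal hydrolysis frees the C9 ketone without touching a stereocentre, since C10 is quaternary.

Step 8
Reactants: 13 3,14-dihydroxy-11,12-dinordriman-9-one
Product: 14 3,14-O-isopropylidene-3,14-dihydroxy-11,12-dinordriman-9-one
Conditions: Me2C(OMe)2, PPTS (cat.), CH2Cl2, rt
Reagents that add atoms: 2,2-dimethoxypropane, COC(C)(C)OC
Why: acetonide formation ties the cis-disposed O3/O14 1,3-diol into a six-membered temporary ring that withstands the base steps that follow.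

Step 9
Reactants: 14 3,14-O-isopropylidene-3,14-dihydroxy-11,12-dinordriman-9-one
Product: 17 3,14-O-isopropylidene-3,14-dihydroxy-11-nordrim-8(12)-en-9-one, via Mannich base 15 (not isolated), via methiodide 16 (not isolated)
Conditions: LiHMDS, THF, −78 °C; CH2=NMe2+ I−, −78 °C to rt; then MeI, rt; then DBU, CH2Cl2, rt
Reagents that add atoms: dimethyl(methylidene)ammonium iodide, C=[N+](C)C.[I-]; iodomethane, CI (methyl of 16 only)
Why: Mannich reaction of the only possible enolate (toward C8, since C10 is quaternary) with Eschenmoser's salt, then quaternisation and E1cB elimination, places C12 as the α-methylene group; no stereocentre is formed.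

Step 10
Reactants: 17 3,14-O-isopropylidene-3,14-dihydroxy-11-nordrim-8(12)-en-9-one
Product: 18 9,11-epoxy-3,14-O-isopropylidenedrim-8(12)-ene-3,14-diol (oxirane oxygen equatorial at C9, C11 axial)
Conditions: Me3S+ I−, n-BuLi, THF, −10 °C; then crude 17, −10 to 0 °C
Reagents that add atoms: trimethylsulfonium iodide, C[S+](C)C.[I-]
Why: Corey–Chaykovsky epoxidation, in which the unstabilised sulfonium ylide adds 1,2 to the carbonyl along the axial trajectory anti to the axial C15 methyl, so C11 becomes axial and the oxirane oxygen equatorial at C9.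

Step 11
Reactants: 18 9,11-epoxy-3,14-O-isopropylidenedrim-8(12)-ene-3,14-diol
Product: 19 3,14-O-isopropylidenedrim-8(12)-ene-3,11,14-triol (free C11 hydroxyl; C9 as in 23)
Conditions: Pd2(dba)3·CHCl3 (2.5 mol%), PBu3 (10 mol%), HCO2H, Et3N, 1,4-dioxane, rt
Reagents that add atoms: none
Why: palladium-catalysed formate hydrogenolysis of an alkenyl oxirane, in which zerovalent palladium ionises the C9–O bond with inversion to a π-allyl complex (C9–C8–C12) and hydride passes from palladium to the more substituted terminus C9, which should give the homoallylic alcohol with the exocyclic C8=C12 bond, C9–H axial and C11 equatorial (cis to C15).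

Step 12
Reactants: 19 3,14-O-isopropylidenedrim-8(12)-ene-3,11,14-triol; 20 7-hydroxy-2H-chromen-2-one (umbelliferone)
Product: 21 7-[(3,14-O-isopropylidene-3,14-dihydroxydrim-8(12)-en-11-yl)oxy]-2H-chromen-2-one
Conditions: PPh3, DIAD, THF, 0 °C to 40 °C
Reagents that add atoms: none
Why: Mitsunobu etherification of the primary C11 alcohol with the acidic phenol of 20; C11 is not stereogenic and the other two hydroxyls are masked.

Step 13
Reactants: 21 7-[(3,14-O-isopropylidene-3,14-dihydroxydrim-8(12)-en-11-yl)oxy]-2H-chromen-2-one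
Product: 22 7-[(3,14-dihydroxydrim-8(12)-en-11-yl)oxy]-2H-chromen-2-one
Conditions: AcOH–H2O (4:1), 40 °C
Reagents that add atoms: none
Why: mild acid hydrolysis of the isopropylidene acetal, which the exocyclic alkene, the aryl ether and the lactone should tolerate.

Step 14
Reactants: 22 7-[(3,14-dihydroxydrim-8(12)-en-11-yl)oxy]-2H-chromen-2-one
Product: 23 7-{[(3R,4R,5S,9R,10R)-14-acetoxy-3-hydroxydrim-8(12)-en-11-yl]oxy}-2H-chromen-2-one (target)
Conditions: Ac2O (1.1 equiv), 2,4,6-collidine, CH2Cl2, −20 to 0 °C
Reagents that add atoms: acetic anhydride, CC(=O)OC(C)=O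
Why: chemoselective acylation, since the primary C14 hydroxyl should react faster than the hindered secondary C3 hydroxyl next to the quaternary C4.

**Compound list**

1 | 2-methylcyclohexane-1,3-dione | CC1C(=O)CCCC1=O | starting material
2 | 2-methyl-3-(trimethylsilyloxy)cyclohex-2-en-1-one | CC1=C(O[Si](C)(C)C)CCCC1=O | intermediate (not isolated)
3 | 2-(dimethoxymethyl)-2-methylcyclohexane-1,3-dione (achiral) | COC(OC)C1(C)C(=O)CCCC1=O | intermediate
4 | 1-methoxy-1,3-bis(trimethylsilyloxy)buta-1,3-diene (bis-silyl dienol ether of methyl acetoacetate) | COC(O[Si](C)(C)C)=CC(=C)O[Si](C)(C)C | starting material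
5 | 2-[1,5-dimethoxy-3-oxo-5-(trimethylsilyloxy)pent-4-en-1-yl]-2-methylcyclohexane-1,3-dione (C1 configuration open) | COC(O[Si](C)(C)C)=CC(=O)CC(OC)C1(C)C(=O)CCCC1=O | intermediate (not isolated)
6 | methyl 4-methoxy-4a-methyl-2,5-dioxo-8a-(trimethylsilyloxy)octahydronaphthalene-1-carboxylate (C10 as in 7, other centres open) | COC(=O)C1C(=O)CC(OC)[C@@]2(C)C(=O)CCCC12O[Si](C)(C)C | intermediate (not isolated)
7 | methyl (4aR)-4a-methyl-2,5-dioxo-2,4a,5,6,7,8-hexahydronaphthalene-1-carboxylate | C1CCC2=C(C(=O)OC)C(=O)C=C[C@@]2(C)C1=O | intermediate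
8 | methyl (4aR)-5,5-(ethylenedioxy)-4a-methyl-2-oxo-2,4a,5,6,7,8-hexahydronaphthalene-1-carboxylate | C1CCC2=C(C(=O)OC)C(=O)C=C[C@@]2(C)C13OCCO3 | intermediate
9 | methyl (4aR)-5,5-(ethylenedioxy)-4a-methyl-2-oxo-2,3,4,4a,5,6,7,8-octahydronaphthalene-1-carboxylate | C1CCC2=C(C(=O)OC)C(=O)CC[C@@]2(C)C13OCCO3 | intermediate
10 | lithium enolate of the trans-fused 8a-hydro β-keto ester | C1CC[C@@H]2C(C(=O)OC)=C(O[Li])CC[C@@]2(C)C13OCCO3 | intermediate (not isolated)
11 | methyl (1S,4aR,8aS)-5,5-(ethylenedioxy)-1,4a-dimethyl-2-oxodecahydronaphthalene-1-carboxylate | C1CC[C@@H]2[C@](C)(C(=O)OC)C(=O)CC[C@@]2(C)C13OCCO3 | intermediate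
12 | (1R,2R,4aR,8aR)-5,5-(ethylenedioxy)-1-(hydroxymethyl)-1,4a-dimethyldecahydronaphthalen-2-ol | C1CC[C@@H]2[C@](C)(CO)[C@H](O)CC[C@@]2(C)C13OCCO3 | intermediate
13 | 3,14-dihydroxy-11,12-dinordriman-9-one | C1CC[C@@H]2[C@](C)(CO)[C@H](O)CC[C@@]2(C)C1=O | intermediate
14 | 3,14-O-isopropylidene-3,14-dihydroxy-11,12-dinordriman-9-one | C1CC[C@@H]2[C@]3(C)COC(C)(C)O[C@@H]3CC[C@@]2(C)C1=O | intermediate
15 | 8-(dimethylaminomethyl) derivative of 14 (C8 configuration open) | CN(C)CC1CC[C@@H]2[C@]3(C)COC(C)(C)O[C@@H]3CC[C@@]2(C)C1=O | intermediate (not isolated)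
16 | trimethylammonium iodide of 15 | C[N+](C)(C)CC1CC[C@@H]2[C@]3(C)COC(C)(C)O[C@@H]3CC[C@@]2(C)C1=O.[I-] | intermediate (not isolated)
17 | 3,14-O-isopropylidene-3,14-dihydroxy-11-nordrim-8(12)-en-9-one | C=C1CC[C@@H]2[C@]3(C)COC(C)(C)O[C@@H]3CC[C@@]2(C)C1=O | intermediate
18 | 9,11-epoxy-3,14-O-isopropylidenedrim-8(12)-ene-3,14-diol | C=C1CC[C@@H]2[C@]3(C)COC(C)(C)O[C@@H]3CC[C@@]2(C)[C@@]14CO4 | intermediate
19 | 3,14-O-isopropylidenedrim-8(12)-ene-3,11,14-triol | C=C1CC[C@@H]2[C@]3(C)COC(C)(C)O[C@@H]3CC[C@@]2(C)[C@@H]1CO | intermediate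
20 | 7-hydroxy-2H-chromen-2-one (umbelliferone) | Oc1ccc2ccc(=O)oc2c1 | starting material
21 | 7-[(3,14-O-isopropylidene-3,14-dihydroxydrim-8(12)-en-11-yl)oxy]-2H-chromen-2-one | C=C1CC[C@@H]2[C@]3(C)COC(C)(C)O[C@@H]3CC[C@@]2(C)[C@@H]1COc1ccc2ccc(=O)oc2c1 | intermediate
22 | 7-[(3,14-dihydroxydrim-8(12)-en-11-yl)oxy]-2H-chromen-2-one | C=C1CC[C@@H]2[C@](C)(CO)[C@H](O)CC[C@@]2(C)[C@@H]1COc1ccc2ccc(=O)oc2c1 | intermediate
23 | 7-{[(3R,4R,5S,9R,10R)-14-acetoxy-3-hydroxydrim-8(12)-en-11-yl]oxy}-2H-chromen-2-one | C=C1CC[C@@H]2[C@](C)(COC(C)=O)[C@H](O)CC[C@@]2(C)[C@@H]1COc1ccc2ccc(=O)oc2c1 | target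

Total step count: 14. Longest linear sequence: 14 steps (1 to 23); 4 and 20 are bought.

**Steps most likely to fail**

Step 2 (proposed new method). The ring closure may discriminate the two enantiotopic carbonyls poorly, the sequence may stall after the first C–C bond because the hindered ketone is activated too slowly, or the acid may cleave the 2,2-diacyl acetal by a retro-Claisen path. The fallback uses known chemistry, sets out from 3 and returns at 7, and breaks the symmetry before the annulation instead of during it. A Noyori-type asymmetric transfer hydrogenation of 3 [RuCl(p-cymene)(TsDPEN), antipode chosen for the 3S carbinol, HCO2Na, water–ethyl acetate] should reduce one enantiotopic carbonyl to (2R,3S)-2-(dimethoxymethyl)-3-hydroxy-2-methylcyclohexan-1-one F1; the minor C10 epimer, which would lead into the enantiomeric series, is removed by chromatography. TBSOTf and 2,6-lutidine should give the silyl ether F2. The TiCl4-mediated [3+3] cyclocondensation of F2 with 4 (CH2Cl2, −78 °C, then DBU) forms the same C1–C2 and C4–C5 bonds and should give the silyloxy dienone F3. HF·pyridine should give the alcohol F4, and Dess–Martin oxidation returns to 7.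

Step 11. Hydride may be transferred to the unhindered terminus C12, giving the endocyclic C8=C9 alkene, or the π-allyl complex may lose a β-hydrogen to a diene, so that regio- and stereocontrol at C9 is lost. The fallback sets out from 18 and returns at 19 and replaces hydride delivery from palladium by a cationic 1,2-hydride shift. A Meinwald rearrangement of 18 (InCl3 cat., THF, rt) should ionise the allylic tertiary C9–O bond and move a hydride from C11 to C9, giving the β,γ-unsaturated aldehyde F5. If its C9 centre is mixed it is equilibrated to the equatorial formyl epimer (Et3N), and NaBH4 (MeOH, 0 °C) gives 19.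

Step 12. Substitution at the β-branched C11 oxyphosphonium ion may be slow, so that elimination or alkylation of the hydrazide takes over. The fallback sets out from 19 and returns at 21 and forms the aryl–oxygen bond instead of the alkyl–oxygen bond: palladium-catalysed C–O cross-coupling of 19 with commercial 7-bromo-2H-chromen-2-one ([Pd(allyl)Cl]2, a di-tert-butyl biaryl phosphine, Cs2CO3, toluene, 80 °C) should give 21 directly; no new compound is made on the way (F0).

**Further compounds**

F1 | step 2 | (2R,3S)-2-(dimethoxymethyl)-3-hydroxy-2-methylcyclohexan-1-one | O=C1CCC[C@H](O)[C@]1(C)C(OC)OC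
F2 | step 2 | (2R,3S)-3-(tert-butyldimethylsilyloxy)-2-(dimethoxymethyl)-2-methylcyclohexan-1-one | O=C1CCC[C@H](O[Si](C)(C)C(C)(C)C)[C@]1(C)C(OC)OC
F3 | step 2 | methyl (4aR,5S)-5-(tert-butyldimethylsilyloxy)-4a-methyl-2-oxo-2,4a,5,6,7,8-hexahydronaphthalene-1-carboxylate | C1CCC2=C(C(=O)OC)C(=O)C=C[C@@]2(C)[C@H]1O[Si](C)(C)C(C)(C)C
F4 | step 2 | methyl (4aR,5S)-5-hydroxy-4a-methyl-2-oxo-2,4a,5,6,7,8-hexahydronaphthalene-1-carboxylate | C1CCC2=C(C(=O)OC)C(=O)C=C[C@@]2(C)[C@H]1O
F5 | step 11 | 3,14-O-isopropylidene-3,14-dihydroxydrim-8(12)-en-11-al | C=C1CC[C@@H]2[C@]3(C)COC(C)(C)O[C@@H]3CC[C@@]2(C)[C@@H]1C=O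
F0 | step 12 | none | none
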